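(The runs stem from a simulated flask with constants of no real substance, noise included.)

The constants of the three steps are not given, so I begin with what needs none of them, a count. The substrate and the coupling partner make the open intermediate, which leaves by meeting one second reagent, to give product, or one capture agent, to give trapped intermediate.

| flask | substrate | coupling partner | second reagent | capture agent | remark | time |
|---|---|---|---|---|---|---|
| dusk | 0.020 M | 0.080 M | 0.012 M | 6 mM | run made earlier |  |
| winter | 0.020 M | 0.080 M | 0.018 M | 6 mM | run made earlier |  |
| spring | 0.020 M | 0.080 M | 0.024 M | 12 mM | run made earlier |  |
| flask | 0.020 M | 0.0800 M | 0.0240 M | 6.00 mM |  | 15 d |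

| run | time / d | substrate / % | product / % |
|---|---|---|---|
| dusk | 0.625 | 9.7 | 33.9 |
| dusk | 1.67 | 1.0 | 51.7 |
| dusk | 3.00 | 0.1 | 58.6 |
| dusk | 5.00 | 0.3 | 58.5 |
| dusk | 8.00 | 0 | 60.0 |
| dusk | 10.0 | 0.3 | 60.3 |
| dusk | 12.0 | 0.3 | 59.5 |
| winter | 1.67 | 0 | 68.8 |
| winter | 3.00 | 0 | 74.2 |
| winter | 5.00 | 0 | 75.7 |
| winter | 6.00 | 0 | 76.5 |
| winter | 8.00 | 0.2 | 77.2 |
| winter | 10.0 | 0 | 76.5 |
| winter | 12.0 | 0 | 76.6 |
| spring | 1.04 | 2.9 | 61.5 |
| spring | 3.00 | 0.6 | 70.6 |
| spring | 6.00 | 0 | 70.1 |
| spring | 8.00 | 0 | 70.9 |
| spring | 12.0 | 0.1 | 71.7 |

(scatter of a reading: 0.5 percentage points)

- reactions considered so far: second reagent + open intermediate -> product; open intermediate + capture agent -> trapped intermediate; substrate + coupling partner -> open intermediate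
- the reaction counts as stopped when no species that holds the substrate changes by six tenths of a point or more over the second half of the time

- at 15 d, what has stopped the reaction, if anything has (the coupling partner has run out first / the second reagent has run out first / all of the substrate has reacted / it is still moving)
- part of the substrate gone at 15 d
- the product standing at 15 d, as a percentage of the substrate charged

I call S = 50.0% the sink surplus, second reagent plus capture agent minus substrate, over the substrate charged, here for the flask. Its sign marks the crossing. The dusk run falls short by 10.0%, and its product levels at 60.3%, close to the 60.0% its second reagent allows. The winter run has a surplus of 20.0% and levels higher, at 76.5%. Control therefore passes between these runs to the substrate, the limiting reagent, and in the flask I expect the substrate to give out first, with the two remainders adding up to S.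

How they divide is a competition. If each step goes with its own reagent times the open intermediate, the logarithm of charge over remainder for second reagent is a constant a, the selectivity factor, times the same logarithm for capture agent. Counting what is not product as trapped, the winter run reads a = 1.24 and the spring run 1.35, so I take their mean, 1.29. For the flask I start from equal remainders, 33.3% of each charge, carry second reagent's over to capture agent's through a, and let S return a new second reagent remainder, 31.0%, then 31.6%. The second reagent consumed gives product, 82.1%.

The weak link is the winter value, whose capture remainder of 6.50% of the substrate charged is smaller than spring's 30.9%, while the scatter stays 0.5 percentage points. Rerun on the spring value, the chain gives 82.5%, a shift of 0.40 points, so my number stands.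

The forecast reads all of the substrate has reacted, 100% gone and 82.3% of product, against my 82.1%, and says “Reagent remains in excess”.

The flask gives 82.5% of product at 15 d, with 100% of the substrate gone: all of the substrate has reacted.

    second reagent + open intermediate → product (k = 0.00200 M⁻¹ s⁻¹)
    open intermediate + capture agent → trapped intermediate (k = 0.00150 M⁻¹ s⁻¹)
    substrate + coupling partner → open intermediate (k = 6.30 × 10⁻⁴ M⁻¹ s⁻¹)

At 15.0 d the substrate, with 0% left, stands below second reagent at 31% and capture agent at 42% of their own charges. Those two remainders, over the substrate charged, come to 50.0%, against the S of 50.0%. With 0.0096 M of second reagent in place of the 0.0240 M in the flask, the neighbour flask is short of sinks by 22.0% of the substrate charged, and it ends with 22.0% of open intermediate.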